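## Retrosynthetic overview

1. The target ⇒ its furan analogue: the (Z)-ene-dione (C10–C13) is unveiled last by singlet-oxygen opening of a 2,5-bridged 3-methylfuran.
2. Butenolide (C4–C6) ⇒ transannular RCM of a 13-membered α-methylene macrolactone ⇒ seco acid (C6–OH + 2-substituted acrylic acid).
3. C6 carbinol ⇒ catalyst-controlled vinylation of a cyclopropanecarbaldehyde; the cyclopropane (C7–C8–C9) and the furan–C9 bond ⇒ one aminocatalytic Friedel–Crafts/3-exo-tet cascade of the furan C–H with (E)-4-bromo-2-methylbut-2-enal (the new step).
4. C14/C1 ⇒ chiral phosphoric acid-catalysed anti-allylboration of 3-methylfurfural with an (E)-allyl-Bpin made from sulcatone (first stereocentres).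
5. Ring order: cyclopropane → macrolactone → butenolide/13-membered carbocycle → ene-dione. Starting materials: sulcatone, 3-methylfurfural, prenyl bromide (all achiral).

Atom labels used below follow the ring atoms of the given SMILES: C1 = CH–isopropenyl, C2/C3 = CH2, C4=C5–C6 = butenolide, C7(Me)/C8/C9 = cyclopropane, C10–C13 = ene-dione (furan carbons before the last step), C14 = CHOAc. In these labels the target is 1S,6S,7S,9S,14S, with a trans ring fusion at the cyclopropane and a Z ene-dione.

Assumption: only substrates, intermediates and the target are numbered; simple reagents are given by name and SMILES in each step.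

## Route

**Step 1**
Reactants: 1, 6-methylhept-5-en-2-one (sulcatone)
Product: 2, 6-methylhepta-1,5-dien-2-yl trifluoromethanesulfonate
Conditions: LDA, THF, −78 °C; PhNTf2, −78 → 0 °C
Reagents that add atoms: N-phenylbis(trifluoromethanesulfonimide), O=S(=O)(N(c1ccccc1)S(=O)(=O)C(F)(F)F)C(F)(F)F
Why: Kinetic deprotonation of the methyl ketone at CH3 and O-triflation of the enolate give the terminal enol triflate.

**Step 2**
Reactants: 2, 6-methylhepta-1,5-dien-2-yl triflate
Product: 3, 2-(trimethylsilyl)ethyl 6-methyl-2-methylidenehept-5-enoate
Conditions: Pd(OAc)2 (5 mol %), PPh3, CO (1 atm), Me3SiCH2CH2OH, Et3N, DMF, 60 °C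
Reagents that add atoms: carbon monoxide, [C-]#[O+]; 2-(trimethylsilyl)ethanol, C[Si](C)(C)CCO
Why: Pd-catalysed alkoxycarbonylation of an enol triflate gives the 2-substituted acrylate; the TMSE ester is later removable with fluoride without touching the C14 acetate.

**Step 3**
Reactants: 3, 2-(trimethylsilyl)ethyl 6-methyl-2-methylidenehept-5-enoate
Product: 4, 2-(trimethylsilyl)ethyl (5E)-7-hydroxy-6-methyl-2-methylidenehept-5-enoate
Conditions: SeO2 (0.5 equiv), t-BuOOH, salicylic acid (cat.), CH2Cl2, rt
Reagents that add atoms: selenium dioxide, O=[Se]=O; tert-butyl hydroperoxide (terminal oxidant), CC(C)(C)OO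
Why: SeO2/TBHP allylic oxidation (ene then [2,3] shift) takes the E-methyl of the electron-rich trisubstituted alkene and ignores the electron-poor acrylate, fixing the E geometry.

**Step 4**
Reactants: 4, the (E)-allylic alcohol
Product: 5, 2-(trimethylsilyl)ethyl (5E)-6-methyl-2-methylidene-7-(4,4,5,5-tetramethyl-1,3,2-dioxaborolan-2-yl)hept-5-enoate
Conditions: B2pin2, Pd(MeCN)4(BF4)2 (5 mol %), DMSO/MeOH, 40 °C
Reagents that add atoms: bis(pinacolato)diboron, CC1(C)OB(OC1(C)C)B1OC(C)(C)C(C)(C)O1
Why: Pd-catalysed allylic borylation through a π-allyl intermediate gives the linear allyl-Bpin with the E geometry retained.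

**Step 5**
Reactants: 5, the (E)-allyl-Bpin; 6, 3-methylfuran-2-carbaldehyde
Product: 7, 2-(trimethylsilyl)ethyl (5S)-5-[(S)-hydroxy(3-methylfuran-2-yl)methyl]-6-methyl-2-methylidenehept-6-enoate
Conditions: (S)-TRIP phosphoric acid (5 mol %), 4 Å MS, toluene, −30 °C; aqueous work-up
Reagents that add atoms: none
Why: Chiral phosphoric acid-catalysed allylboration through a closed chair transition state; (S)-TRIP is expected to select the aldehyde Si face (14S, sense to be confirmed), and the E γ-substituent sits equatorial, giving the anti C1 centre (1S).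

**Step 6**
Reactants: 7, the homoallylic furyl carbinol
Product: 8, 2-(trimethylsilyl)ethyl (5S)-5-[(S)-acetoxy(3-methylfuran-2-yl)methyl]-6-methyl-2-methylidenehept-6-enoate
Conditions: Ac2O, pyridine, DMAP (cat.), CH2Cl2, 0 °C → rt
Reagents that add atoms: acetic anhydride, CC(=O)OC(C)=O
Why: DMAP-catalysed acylation installs the natural C14 acetate early, which also blocks this hydroxyl during the later lactonization.

**Step 7**
Reactants: 9, 1-bromo-3-methylbut-2-ene (prenyl bromide)
Product: 10, (2E)-4-bromo-2-methylbut-2-enal
Conditions: SeO2 (1.2 equiv), 1,4-dioxane, 75 °C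
Reagents that add atoms: selenium dioxide, O=[Se]=O
Why: Riley oxidation of the E-methyl group of the trisubstituted alkene gives the E-enal directly.

**Step 8 (new step)**
Reactants: 8, the furfuryl acetate (free furan C5–H); 10, (2E)-4-bromo-2-methylbut-2-enal
Product: 11, 2-(trimethylsilyl)ethyl (5S)-5-[(S)-acetoxy{5-[(1S,2S)-2-formyl-2-methylcyclopropyl]-3-methylfuran-2-yl}methyl]-6-methyl-2-methylidenehept-6-enoate
Conditions: 9-amino-9-deoxy-epi-quinine (20 mol %), TFA (40 mol %), CHCl3, 0 °C → rt; then 2,6-lutidine (1.5 equiv). The quinidine-derived pseudo-enantiomer gives the opposite C9 sense, so the catalyst is assigned on the first run.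
Reagents that add atoms: none
Why: Proposed new method: an iminium–enamine "arylative cyclopropanation" in which the primary-amine iminium of the α-branched γ-bromo-enal is attacked at Cβ by the furan C5 position (Friedel–Crafts conjugate addition, catalyst face control sets C9), and the enamine freed by lutidine then displaces the adjacent CH2Br in a 3-exo-tet alkylation that creates quaternary C7 with the bulky iminium (later CHO) trans to the furan and the methyl cis, as the target requires; the closest known chemistry is aminocatalytic Michael-initiated ring-closure cyclopropanation of enals with bromomalonates and primary-amine iminium–enamine cascades of α-branched enals (indole addition then α-functionalization), but an arene C–H nucleophile with the leaving group on the enal γ-carbon has not been shown to give cyclopropanes.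

**Step 9**
Reactants: 11, the cyclopropanecarbaldehyde
Product: 12, 2-(trimethylsilyl)ethyl (5S)-5-[(S)-acetoxy{5-[(1S,2S)-2-[(1S)-1-hydroxyprop-2-en-1-yl]-2-methylcyclopropyl]-3-methylfuran-2-yl}methyl]-6-methyl-2-methylidenehept-6-enoate
Conditions: (CH2=CH)2Zn (2 equiv, salt-free), (−)-MIB (10 mol %), toluene, −10 → 0 °C
Reagents that add atoms: divinylzinc, C=C[Zn]C=C
Why: Amino-alcohol-catalysed vinylzinc addition is chemoselective for the non-enolizable α-quaternary aldehyde and reagent-controlled; (−)-MIB is expected to deliver vinyl to the Si face, giving 6S.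

**Step 10**
Reactants: 12, the TMSE ester vinyl carbinol
Product: 13, (5S)-5-[(S)-acetoxy{5-[(1S,2S)-2-[(1S)-1-hydroxyprop-2-en-1-yl]-2-methylcyclopropyl]-3-methylfuran-2-yl}methyl]-6-methyl-2-methylidenehept-6-enoic acid
Conditions: TBAF, THF, 0 °C → rt
Reagents that add atoms: none
Why: Fluoride-induced fragmentation of the TMSE ester frees the acid under non-acidic conditions that spare the acetate and the acid-sensitive furyl cyclopropylcarbinol.

**Step 11**
Reactants: 13, the seco acid
Product: 14, (1S,6S,7S,9S,14S) macrolactone: 13-membered ring (counted through the furan O) in which C6–O is acylated by the C4 acrylic acid; it carries C6-vinyl, C4=CH2, the trans 1-methylcyclopropane (C7–C9), the 2,5-linked 3-methylfuran, C14-OAc and C1-isopropenyl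
Conditions: MNBA, DMAP, toluene (1 mM, syringe-pump addition), 60 °C
Reagents that add atoms: none
Why: Shiina macrolactonization under high dilution; C6–OH is the only free hydroxyl, and the furan and cyclopropane restrict the chain conformations.

**Step 12**
Reactants: 14, the α-methylene macrolactone
Product: 15, (1S,6S,7S,9S,14S) furanobutenolide macrocycle: the target skeleton with a 3-methylfuran-2,5-diyl in place of the C10–C13 ene-dione
Conditions: Grubbs II (10 mol %), toluene (2 mM), 80 °C
Reagents that add atoms: none
Why: Ring-closing metathesis of the allylic 2-substituted acrylate (loss of ethylene) forms the five-membered butenolide with its trisubstituted C4=C5 bond and thereby the bridged 13-membered carbocycle; the isopropenyl group is a poor partner and could only close an unfavourable ring.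

**Step 13**
Reactants: 15, the furanobutenolide macrocycle
Product: 16, the target
Conditions: O2, hν (visible), tetraphenylporphyrin (cat.), CH2Cl2, −78 °C; then Me2S, −78 °C → rt
Reagents that add atoms: oxygen, O=O
Why: [4+2] addition of singlet oxygen to the electron-rich trialkylfuran and Me2S reduction of the endoperoxide give the ene-1,4-dione with Z geometry fixed by the furan, much faster than an ene reaction at the isopropenyl group.

## Compound list

1 | 6-methylhept-5-en-2-one | CC(=O)CCC=C(C)C | starting material
2 | 6-methylhepta-1,5-dien-2-yl trifluoromethanesulfonate | C=C(OS(=O)(=O)C(F)(F)F)CCC=C(C)C | intermediate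
3 | 2-(trimethylsilyl)ethyl 6-methyl-2-methylidenehept-5-enoate | C=C(CCC=C(C)C)C(=O)OCC[Si](C)(C)C | intermediate
4 | 2-(trimethylsilyl)ethyl (5E)-7-hydroxy-6-methyl-2-methylidenehept-5-enoate | C=C(CC/C=C(\C)CO)C(=O)OCC[Si](C)(C)C | intermediate
5 | 2-(trimethylsilyl)ethyl (5E)-6-methyl-2-methylidene-7-(pinacolboryl)hept-5-enoate | C=C(CC/C=C(\C)CB1OC(C)(C)C(C)(C)O1)C(=O)OCC[Si](C)(C)C | intermediate
6 | 3-methylfuran-2-carbaldehyde | Cc1ccoc1C=O | starting material
7 | TMSE (5S)-5-[(S)-hydroxy(3-methylfuran-2-yl)methyl]-6-methyl-2-methylidenehept-6-enoate | C=C(C)[C@H](CCC(=C)C(=O)OCC[Si](C)(C)C)[C@H](O)c1occc1C | intermediate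
8 | TMSE (5S)-5-[(S)-acetoxy(3-methylfuran-2-yl)methyl]-6-methyl-2-methylidenehept-6-enoate | C=C(C)[C@H](CCC(=C)C(=O)OCC[Si](C)(C)C)[C@H](OC(C)=O)c1occc1C | intermediate
9 | 1-bromo-3-methylbut-2-ene | CC(C)=CCBr | starting material
10 | (2E)-4-bromo-2-methylbut-2-enal | O=C/C(C)=C/CBr | intermediate
11 | cyclopropanecarbaldehyde (name in Step 8) | C=C(C)[C@H](CCC(=C)C(=O)OCC[Si](C)(C)C)[C@H](OC(C)=O)c1oc(cc1C)[C@H]2C[C@]2(C)C=O | intermediate
12 | C6 vinyl carbinol (name in Step 9) | C=C(C)[C@H](CCC(=C)C(=O)OCC[Si](C)(C)C)[C@H](OC(C)=O)c1oc(cc1C)[C@H]2C[C@]2(C)[C@@H](O)C=C | intermediate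
13 | seco acid (name in Step 10) | C=C(C)[C@H](CCC(=C)C(=O)O)[C@H](OC(C)=O)c1oc(cc1C)[C@H]2C[C@]2(C)[C@@H](O)C=C | intermediate
14 | 13-membered α-methylene macrolactone (Step 11) | C=C(C)[C@@H]1CCC(=C)C(=O)O[C@@H](C=C)[C@@]2(C)C[C@@H]2c3cc(C)c(o3)[C@H]1OC(C)=O | intermediate
15 | furanobutenolide macrocycle (Step 12) | C=C(C)[C@@H]1CCC2=C[C@H](OC2=O)[C@@]2(C)C[C@@H]2c3cc(C)c(o3)[C@H]1OC(C)=O | intermediate
16 | target | C=C(C)[C@@H]1CCC2=C[C@H](OC2=O)[C@@]2(C)C[C@@H]2C(=O)/C=C(/C)C(=O)[C@H]1OC(C)=O | target

## Step count and risks

Total steps: 13. Longest linear sequence: 12 (Steps 1–6 and 8–13, from sulcatone); Step 7 is a one-step side branch.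

Steps most likely to fail:

1. **Step 8 (proposed cascade).** Risks are N-alkylation of the primary-amine catalyst by the bromide, low furan nucleophilicity toward the α-branched iminium, and lability of the furfuryl acetate and of the furyl/formyl cyclopropane. Fallback (known chemistry): brominate 8 at furan C5 (NBS) and run a stereoretentive Suzuki–Miyaura coupling with an enantioenriched trans-cyclopropyl boronate. That boronate comes from Charette asymmetric Simmons–Smith cyclopropanation of (E)-2-methyl-3-(pinacolboryl)prop-2-en-1-ol. Oxidation of CH2OH to CHO then gives 11.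

2. **Step 11 (macrolactonization onto the hindered C6 carbinol).** Fallback: change the ring-closing bond. Run RCM on 12 first to close the carbocycle at C4=C5, then lactonize the γ-hydroxy enoate after TBAF; this needs the ester cis to C6, which is not guaranteed.

3. **Step 12 (transannular RCM).** The macrolactone must adopt the s-cis ester conformation for the two alkenes to meet. Fallback: build the butenolide before ring closure. Esterify a cyclopropyl-boronate vinyl carbinol fragment intermolecularly with the acid from 8, do the RCM on the open chain, brominate the furan at C5, and close the macrocycle at C9–C10 by intramolecular Suzuki–Miyaura coupling.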